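A small charge of nucleophile, less than the electrophile beside it, can be consumed two ways: into target, or two at a time into homo dimer.

    acid set free + free base ⇌ idle adduct, settled at all times (K1 = 60 M⁻¹)
    electrophile + nucleophile → acid set free + target (k2 = 1.1 M⁻¹ s⁻¹)
    nucleophile + acid set free ⇌ protonated nucleophile, settled at all times (K3 = 880 M⁻¹)
    acid set free + free base ⇌ salt of the base, settled at all times (K4 = 5.6 M⁻¹)
    2 nucleophile → homo dimer (k5 = 0.44 M⁻¹ s⁻¹)

| flask | electrophile | nucleophile | free base | time |
|---|---|---|---|---|
| larch | 0.067 M | 0.0536 M | 0.300 M | 80 s |
| elm | 0.067 M | 0.0536 M | 0.200 M | 80 s |
| alder | 0.067 M | 0.0536 M | 0.450 M | 80 s |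

- amounts and yields of acid set free count idle adduct too
- a step written with two of one species runs at k times the square of its concentration and takes two of it each time
- run time (larch): 80 s

- part of the electrophile that has reacted at the end, larch
- part of the electrophile that has reacted at the end, elm
- part of the electrophile that has reacted at the end, alder
- what raising the concentration of free base from its lowest to its highest value here does to the part of the electrophile that has reacted (changes below 5 percentage points count as none) (no change / it falls / it rises)

**Bench rule.** Nucleophile is the limiting reagent, taken one for one by electrophile. Larch, elm and alder therefore share a first ceiling, c(nucleophile)/c(electrophile) = 80.0% of the electrophile reacted.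

**The border.** That rule needs the target step to outrun the dimer step by far. Just after the start in larch, the target step uses nucleophile 1.6 times as fast as the dimer step, so the rule is already past its border.

**The correction.** At any moment, with the concentrations of that moment, each nucleophile taken into target is accompanied by S·c(nucleophile)/c(electrophile) lost to homo dimer, where the selectivity factor S = 2·0.44 M⁻¹ s⁻¹/1.1 M⁻¹ s⁻¹ = 0.800. Integrated from the charges down to zero free nucleophile, this leaves a fraction (1 − (1 − S)·c(nucleophile)/c(electrophile))^(1/(1 − S)) of the electrophile, with charged concentrations in the formula. The result is 58.2%, the dimer-corrected yield: the part of the electrophile reacted once free nucleophile reaches zero, reckoned with protonated nucleophile set aside. The correction takes 22 percentage points off the ceiling.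

**Its reach.** This reckoning has no clock, and protonated nucleophile enters neither the target step nor the dimer step. It has no base term either, so it shows no trend across larch, elm and alder. With nucleophile as charged, the electrophile's half-life by the target step alone, 12 s, is short against 80 s, so the reckoning takes 58.2% as its estimate for that time.

**Forecast.** The forecast gives 54% for larch (51.5% to 56%), 52.4% for elm (50% to 55%) and 55% for alder (52.5% to 57.5%), with the trend no change. Its ground: “Late-stage nucleophile depletion limits all three runs”.

**Result.** The simulation gives 54.1% for larch, 52.8% for elm and 55.1% for alder, a change of 2.3 points from elm to alder, so the trend is no change. At 80.0 s, larch still holds 0.00346 M protonated nucleophile beside 4.2% of its nucleophile free. At 800 s, larch reads 62.3%, which is 4.1 points above the dimer-corrected yield. For a flask like larch with 0.11 M electrophile, the ceiling is 48.7% and the dimer-corrected yield 40.1%; that flask reads 39.9% at 80.0 s.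

(Its constants are those of an exercise; the flask was simulated.)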